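Remark on the chemistry: the target has no stereocentre and is taken as the 11,12-dihydro tautomer with both nitrogen atoms as N–H, as its SMILES string shows.

Numbering used throughout: 1 veratrole; 2 its 3,6-dilithio derivative; 3 the ring C bis(pinacol boronate); 4 2-bromo-5-chloroaniline; 5 its acetamide; 6 the bis-acetanilide terphenyl; 7 the monocyclised N-acetylcarbazole; 8 the 11,12-diacetyl indolocarbazole; 9 borregomycin E.

## Analysis of the target

Borregomycin E 9 is a flat, pentacyclic indolo[2,3-a]carbazole made of two chlorobenzene rings (A and E), two pyrrole rings (B and D) and a central benzene ring C. It has no stereocentre, and a twofold symmetry exchanges the two indole halves, so every operation can be run in duplicate on a symmetric intermediate. Ring C is fully substituted in a fixed order: methoxy groups on C5 and C6, the aryl carbons C4a and C6b on C4b and C6a, and the nitrogen atoms N12 and N11 on C11b and C11a. The sensitive parts are the electron-rich dimethoxy core, which drifts towards ortho-quinone-type oxidation once the nitrogen atoms are free, and the two neighbouring N–H groups in the bay. The aryl chlorides at C2 and C9 rule out hydrogenolysis, dissolving metals and electron-rich zerovalent palladium catalysts at high temperature. The difficulty is to assemble the hexasubstituted ring C without regiochemical ambiguity and to place two nitrogen atoms on adjacent carbons. The strategy rests on one feature: C11a is para to the methoxy-bearing C5 and C11b is para to C6, so that cutting N11–C11a and N12–C11b leaves ring C as a 3,6-diarylveratrole whose only two C–H carbons are the positions at which an oxidised veratrole ring accepts a nitrogen nucleophile.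

## Retrosynthetic reasoning

9 to 8. The two N–H groups are uncovered last by cutting two N–acetyl bonds. The acetyl groups are kept until then because they make each nitrogen a usable partner in the oxidative ring closure and hold the oxidation potential of the pentacycle above the working potential. On carbazole-type nitrogen they come off by mild base-mediated solvolysis, which the methoxy groups and aryl chlorides ignore.

8 to 6. The bonds N11–C11a and N12–C11b are cut. Cutting here, and not at a C–C bond of ring C, leaves ring C intact with both methoxy groups in place, so no benzannulation and no later oxygenation are needed. The precursor 6 is a symmetric terphenyl. The forward reaction has to remove four hydrogen atoms (two N–H, two C–H) and form two N–C bonds, one after the other through 7, without any prior functionalisation of ring C. An anodic dehydrogenative coupling does this.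

6 to 3 and 5. The biaryl bonds C4a–C4b and C6a–C6b are cut. Boron is placed on ring C and bromine on the anilide ring, so that the chloroaniline unit enters as a simple bromide and the only selectivity required is bromine before chlorine in oxidative addition. Both bonds are made in one operation because 3 is symmetric.

5 to 4, and 3 to 1 through 2. The acetamide 5 comes from the aniline 4 by N-acetylation. The two C–B bonds of 3 are traced back to the C–H bonds of 1 that lie ortho to the methoxy groups. The same methoxy groups that later steer the anodic closure direct a double lithiation to C3 and C6, giving 2, which is trapped with a boron electrophile.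

## Alternatives that were turned down

Alternative 1: Both pyrrole rings are cut at once, at N11–C11a, N12–C11b, C4a–C4b and C6a–C6b. This leads to two molecules of 5-chloro-2-iodoaniline A1 and the symmetric conjugated diyne 1,6-bis(tert-butyldimethylsilyloxy)hexa-2,4-diyne A2, whose central single bond becomes C11a–C11b. In the forward sense, Pd(OAc)2 with LiCl and K2CO3 generates zerovalent palladium, which inserts into the C–I bond of A1; the arylpalladium adds across one alkyne of A2 and nitrogen then displaces the metal. Repeating this on the second alkyne should give the biindole A3.
- For: four bonds and two rings form in one flask from the very simple pieces A1 and A2, the nitrogen atoms stay unsubstituted so there is no bay crowding, and the C–I bond of A1 reacts well before its C–Cl bond.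
- Against: Larock insertion normally places the bulkier alkyne substituent next to nitrogen. In A2 the silyloxymethyl group is bulkier than the rod-shaped alkynyl group, so the required orientation is not assured in either annulation.
- Against: A3 still lacks ring C. The C5–C6 bond and both oxygen atoms would have to be added by desilylation, oxidation of both carbinols to the aldehyde level, ring closure and O-methylation, four or more further steps through air-sensitive intermediates.
- Comparison: this alternative is stronger in bonds formed per step and needs no nitrogen protecting group. The chosen route has ring C complete with both methoxy groups from the first step, offers no regiochemical choice in its key step, and needs five steps in all.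

Alternative 2: Only the C5–C6 bond of ring C is cut, which leads to the dialdehyde A4. A triazolium-derived N-heterocyclic carbene, set free with DBU, adds to one formyl group of A4 and turns it into an acyl anion equivalent that attacks the other formyl group. The resulting hydroxy ketone tautomerises to the aromatic 5,6-diol A5.
- For: the gain of aromaticity drives the closure, both oxygen atoms arrive on the right carbons at the right oxidation level, and the conditions are mild and metal-free.
- Against: A4 needs its biindole core to be built, N-protected and formylated twice, so the sequence up to the key step is already longer than the whole chosen route.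
- Against: the two SEM groups of A4 meet in the bay in the syn-coplanar conformation needed for closure. This is the same crowding as in 8, but with larger groups.
- Against: A5 is an electron-rich catechol that can oxidise to the ortho-quinone before it is methylated.
- Against: removal of two SEM groups from neighbouring indolic nitrogen atoms tends to stop at the N-hydroxymethyl stage, or to bridge N11 and N12 with the one-carbon fragment that is released.
- Comparison: this alternative is milder and needs no electrolysis cell, and on those points it is stronger. The chosen route is about half as long and never passes through a free catechol.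

Alternative 3: Ring C and both pyrrole rings are disconnected together at C11b–C4b, C5–C6 and C6a–C11a. The precursor is the triyne A6, in which an alkyne carrying two sulfonamide nitrogen atoms is tethered through the two chlorophenylene rings to two methoxyalkynes. RhCl(PPh3)3, a complex of monovalent rhodium, couples two alkynes of A6 to a rhodacyclopentadiene, inserts the third and releases the arene A7 by reductive elimination.
- For: three rings and three C–C bonds form in one isomerisation without by-product, the tethers fix the position of all six substituents on ring C, and only sulfonyl removal separates A7 from the target.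
- Against: all three alkynes of A6 carry heteroatoms (one ynediamide, two ynol ethers) and are prone to hydration and nucleophilic addition.
- Against: building A6 needs two N-alkynylations on the same two-carbon unit and the installation of methoxyethynyl groups on rings that also carry chlorine, a long sequence with little close analogy for the ynediamide part.
- Against: A7 has two sulfonyl groups in the bay, and their removal calls for stronger nucleophiles or reducing metals, the latter a threat to the aryl chlorides.
- Comparison: in the key step itself this alternative is stronger in bond count and atom economy. The chosen route offers a precursor made in three routine steps from stable compounds and confines the uncertain chemistry to a single late step on cheap material.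

Key step: step 4

## Route

Step 1
Reactants: 1 1,2-dimethoxybenzene (veratrole)
Product: 3 2,2'-(2,3-dimethoxy-1,4-phenylene)bis(4,4,5,5-tetramethyl-1,3,2-dioxaborolane), via 3,6-dilithioveratrole 2 (not isolated)
Conditions: n-BuLi (3 equiv), TMEDA (3 equiv), Et2O/hexane, 0 °C to reflux; then iPrOBpin (3.5 equiv), −78 °C to rt; 1 M aq. HCl to pH 6
Reagents that add atoms: 2-isopropoxy-4,4,5,5-tetramethyl-1,3,2-dioxaborolane (iPrOBpin), CC(C)OB1OC(C)(C)C(C)(C)O1
Why: Double directed ortho-metalation: each methoxy oxygen binds lithium (TMEDA breaks up the aggregates) and delivers the base to its own free ortho position, C3 and C6; the two aryllithium carbons of 2 then add to the borate ester and the ate complexes lose isopropoxide (electrophilic borylation of an aryllithium).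

Step 2
Reactants: 4 2-bromo-5-chloroaniline
Product: 5 N-(2-bromo-5-chlorophenyl)acetamide
Conditions: Ac2O (1.2 equiv), pyridine, cat. DMAP, CH2Cl2, 0 °C to rt
Reagents that add atoms: acetic anhydride, CC(=O)OC(C)=O
Why: N-Acetylation of a weakly nucleophilic haloaniline under nucleophilic catalysis by DMAP; the acetamide supplies the N–H donor and the nitrogen protecting group that step 4 needs.

Step 3
Reactants: 3 2,2'-(2,3-dimethoxy-1,4-phenylene)bis(4,4,5,5-tetramethyl-1,3,2-dioxaborolane); 5 N-(2-bromo-5-chlorophenyl)acetamide (2.2 equiv)
Product: 6 N,N'-[(2,3-dimethoxy-1,4-phenylene)bis(5-chloro-2,1-phenylene)]diacetamide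
Conditions: Pd(PPh3)4 (5 mol %), 2 M aq. K2CO3, 1,4-dioxane, 90 °C, degassed
Reagents that add atoms: none
Why: Twofold Suzuki–Miyaura coupling; PPh3-ligated zerovalent palladium inserts into the C–Br bond of 5 and leaves both C–Cl bonds alone, and each new biaryl bond (C4a–C4b and C6a–C6b) carries only two ortho substituents, so transmetalation and reductive elimination should not be unduly hindered.

Step 4
Reactants: 6 N,N'-[(2,3-dimethoxy-1,4-phenylene)bis(5-chloro-2,1-phenylene)]diacetamide
Product: 8 11,12-diacetyl-2,9-dichloro-5,6-dimethoxy-11,12-dihydroindolo[2,3-a]carbazole, via monocyclised N-acetylcarbazole 7 (not isolated)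
Conditions: constant current (ca. 5 mA cm−2, 4.5–5 F mol−1), graphite anode, Pt cathode, undivided cell, NBu4PF6 (0.05 M), HFIP, rt to 40 °C
Reagents that add atoms: none
Why: The closest known reaction type is the anodic dehydrogenative N–H/C–H cyclisation of N-acyl-2-aminobiaryls to N-acylcarbazoles, run here twice on one terphenyl. One-electron oxidation at graphite in HFIP, a solvent that stabilises radical cations, gives either an amidyl radical (the N–H proton is taken by the hexafluoroisopropoxide formed at the cathode) or the radical cation of the veratrole-type ring C; nitrogen then bonds to the ring C carbon ortho to the biaryl bond, and loss of a second electron and a proton restores the aromatic ring. The first closure forms N11–C11a and with it pyrrole ring D, a five-membered closure of nitrogen onto an sp2 carbon of ring C, and should give 7. The second closure repeats this at C1 of 7, the future C11b, forming N12–C11b and pyrrole ring B to give 8, while the cathode reduces the released protons to H2; no stereocentre is formed. Each nitrogen can reach only two carbons of ring C, one bearing methoxy and one bearing hydrogen; the C–H carbon is para to a methoxy group, where the oxidised veratrole carries most of its positive charge, and only there can a proton leave to rearomatise, so C11a and C11b are the favoured sites. The C–Cl bonds are not oxidised at this potential, the N-acetyl groups keep the product harder to oxidise than 6, and ring C of 8 has no C–H bond left for further coupling. The two acetyl groups of 8 meet in the bay and must twist out of the ring plane, which makes the second closure the demanding one.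

Step 5
Reactants: 8 11,12-diacetyl-2,9-dichloro-5,6-dimethoxy-11,12-dihydroindolo[2,3-a]carbazole
Product: 9 borregomycin E, 2,9-dichloro-5,6-dimethoxy-11,12-dihydroindolo[2,3-a]carbazole
Conditions: K2CO3 (cat.), MeOH/THF, rt, argon
Reagents that add atoms: none
Why: Base-mediated methanolysis of N-acylcarbazole-type amides: the nitrogen lone pairs belong to the aromatic pyrrole rings and the acetyl groups are twisted, so the carbonyls behave like active esters and the carbazolide is a good leaving group; aryl chlorides and methyl ethers are inert to K2CO3 in MeOH.

## Compound list

1 | 1,2-dimethoxybenzene (veratrole) | COc1ccccc1OC | starting material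
2 | 3,6-dilithio-1,2-dimethoxybenzene | [Li]c1ccc([Li])c(OC)c1OC | intermediate
3 | 2,2'-(2,3-dimethoxy-1,4-phenylene)bis(4,4,5,5-tetramethyl-1,3,2-dioxaborolane) | COc1c(B2OC(C)(C)C(C)(C)O2)ccc(B2OC(C)(C)C(C)(C)O2)c1OC | intermediate
4 | 2-bromo-5-chloroaniline | Nc1cc(Cl)ccc1Br | starting material
5 | N-(2-bromo-5-chlorophenyl)acetamide | CC(=O)Nc1cc(Cl)ccc1Br | intermediate
6 | N,N'-[(2,3-dimethoxy-1,4-phenylene)bis(5-chloro-2,1-phenylene)]diacetamide | CC(=O)Nc1cc(Cl)ccc1-c1ccc(-c2ccc(Cl)cc2NC(C)=O)c(OC)c1OC | intermediate
7 | N-[2-(9-acetyl-7-chloro-3,4-dimethoxy-9H-carbazol-2-yl)-5-chlorophenyl]acetamide | COc1c(OC)c2c3ccc(Cl)cc3n(C(C)=O)c2cc1-c1ccc(Cl)cc1NC(C)=O | intermediate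
8 | 11,12-diacetyl-2,9-dichloro-5,6-dimethoxy-11,12-dihydroindolo[2,3-a]carbazole | COc1c(OC)c2c3ccc(Cl)cc3n(C(C)=O)c2c2n(C(C)=O)c3cc(Cl)ccc3c12 | intermediate
9 | borregomycin E, 2,9-dichloro-5,6-dimethoxy-11,12-dihydroindolo[2,3-a]carbazole | COc1c(OC)c2c3ccc(Cl)cc3[nH]c2c2[nH]c3cc(Cl)ccc3c12 | target

## Step count and least certain steps

Total step count: 5. Longest linear sequence: 4 steps (1 to 3 to 6 to 8 to 9; the branch 4 to 5 is one step and joins at step 3).

Step 4 (key step). The first closure to 7 should be straightforward. The likely failure is a stall before the second closure, because the acetyl group on N11 and the incoming acetamide nitrogen crowd each other in the bay and both acyl groups must leave the ring plane. Prolonged electrolysis to force conversion could then bring on solvolytic loss of a twisted acetyl group followed by over-oxidation of the freed N–H carbazole. Oxidative demethylation of ring C towards quinone-type material and intermolecular coupling of radical cations are further possibilities. Fallback, setting out from 3: Suzuki coupling (Pd(PPh3)4, aq. K2CO3, dioxane, 90 °C) with commercial 1-bromo-4-chloro-2-nitrobenzene F1 should give 1,4-bis(4-chloro-2-nitrophenyl)-2,3-dimethoxybenzene F2. Heating F2 with PPh3 in 1,2-dichlorobenzene at 180 °C is a double Cadogan reductive cyclisation: each nitro group is deoxygenated to a nitrene-type species that inserts into the neighbouring C–H bond of ring C. It forms the same two N–C bonds on unsubstituted nitrogen, where no bay crowding arises, and comes back to the route at 9 directly, so that neither 8 nor step 5 is needed.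

Step 3. Protodeboronation of the ortho-methoxy boronate may outrun the second transmetalation, so that the coupling stops after one arylation. Chelation of palladium by the ortho-acetamido group after oxidative addition may slow transmetalation further. Fallback with reversed polarity, setting out from 1 and 5: the dilithio species 2 made from 1 as in step 1 is quenched with 1,2-dibromotetrachloroethane to give 1,4-dibromo-2,3-dimethoxybenzene F3. Compound 5 is borylated (B2pin2, Pd(dppf)Cl2, KOAc, dioxane, 85 °C) to N-[5-chloro-2-(4,4,5,5-tetramethyl-1,3,2-dioxaborolan-2-yl)phenyl]acetamide F4. Suzuki coupling of F3 with two equivalents of F4 (Pd(PPh3)4, aq. K2CO3, dioxane, 90 °C) comes back to the route at 6.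

Step 1. The second metalation may stay incomplete because the monolithiated species aggregates and precipitates, and an aryllithium may add to a boronate already formed; both lead to mixtures of mono- and bis-borylated material. Fallback by two separate mono-metalations with silicon as placeholder, setting out from 1: n-BuLi/TMEDA and then Me3SiCl should give (2,3-dimethoxyphenyl)trimethylsilane F5, and a second cycle of the same kind (2,3-dimethoxy-1,4-phenylene)bis(trimethylsilane) F6. Ipso-iododesilylation of F6 with ICl in CH2Cl2 at 0 °C should give 1,4-diiodo-2,3-dimethoxybenzene F7, and double Miyaura borylation of F7 (B2pin2, Pd(dppf)Cl2, KOAc, dioxane, 85 °C) comes back to the route at 3.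

## Further compounds

F1 | step 4 | 1-bromo-4-chloro-2-nitrobenzene | O=[N+]([O-])c1cc(Cl)ccc1Br
F2 | step 4 | 1,4-bis(4-chloro-2-nitrophenyl)-2,3-dimethoxybenzene | COc1c(-c2ccc(Cl)cc2[N+](=O)[O-])ccc(-c2ccc(Cl)cc2[N+](=O)[O-])c1OC
F3 | step 3 | 1,4-dibromo-2,3-dimethoxybenzene | COc1c(Br)ccc(Br)c1OC
F4 | step 3 | N-[5-chloro-2-(4,4,5,5-tetramethyl-1,3,2-dioxaborolan-2-yl)phenyl]acetamide | CC(=O)Nc1cc(Cl)ccc1B1OC(C)(C)C(C)(C)O1
F5 | step 1 | (2,3-dimethoxyphenyl)trimethylsilane | COc1cccc([Si](C)(C)C)c1OC
F6 | step 1 | (2,3-dimethoxy-1,4-phenylene)bis(trimethylsilane) | COc1c([Si](C)(C)C)ccc([Si](C)(C)C)c1OC
F7 | step 1 | 1,4-diiodo-2,3-dimethoxybenzene | COc1c(I)ccc(I)c1OC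
A1 | alternative 1 | 5-chloro-2-iodoaniline | Nc1cc(Cl)ccc1I
A2 | alternative 1 | 1,6-bis(tert-butyldimethylsilyloxy)hexa-2,4-diyne | CC(C)(C)[Si](C)(C)OCC#CC#CCO[Si](C)(C)C(C)(C)C
A3 | alternative 1 | 3,3'-bis(tert-butyldimethylsilyloxymethyl)-6,6'-dichloro-1H,1'H-2,2'-biindole | CC(C)(C)[Si](C)(C)OCc1c(-c2[nH]c3cc(Cl)ccc3c2CO[Si](C)(C)C(C)(C)C)[nH]c2cc(Cl)ccc12
A4 | alternative 2 | 6,6'-dichloro-1,1'-bis(2-trimethylsilylethoxymethyl)-2,2'-biindole-3,3'-dicarbaldehyde | O=Cc1c(-c2n(COCC[Si](C)(C)C)c3cc(Cl)ccc3c2C=O)n(COCC[Si](C)(C)C)c2cc(Cl)ccc12
A5 | alternative 2 | 2,9-dichloro-11,12-bis(2-trimethylsilylethoxymethyl)indolo[2,3-a]carbazole-5,6-diol | Oc1c(O)c2c3ccc(Cl)cc3n(COCC[Si](C)(C)C)c2c2n(COCC[Si](C)(C)C)c3cc(Cl)ccc3c12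
A6 | alternative 3 | N,N'-(ethyne-1,2-diyl)bis{N-[5-chloro-2-(methoxyethynyl)phenyl]methanesulfonamide} | COC#Cc1ccc(Cl)cc1N(C#CN(c1cc(Cl)ccc1C#COC)S(C)(=O)=O)S(C)(=O)=O
A7 | alternative 3 | 2,9-dichloro-5,6-dimethoxy-11,12-bis(methylsulfonyl)indolo[2,3-a]carbazole | COc1c(OC)c2c3ccc(Cl)cc3n(S(C)(=O)=O)c2c2n(S(C)(=O)=O)c3cc(Cl)ccc3c12
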